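**Retrosynthetic overview**
1. The target is a C20 prostanoid chain (C1–C20, prostane numbering) carrying OMe and a 12-acetate, with one stereocentre (12R), a C10 chloride and 5Z, 7E, 14Z alkenes.
2. The cyclopentenone is closed last, through C8–C12, by conrotatory 4π closure of an open-chain C20 9-oxidopentadienyl ketone. This is the bond and the kind of intermediate of the allene oxide → oxidopentadienyl cation → preclavulone closure, run at the oxidation level of the target. The same flask adds C13–C20, acetylates O12 and makes the 7E alkene by E1cB.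
3. That open-chain species is released when a (Z)-oct-2-enyl metal adds to C12 of an enol lactone, a (Z)-4-chloro-5-ylidenebutenolide (C1–C12), which stores O9 and holds C9 cis to C12.
4. The butenolide comes from tandem Sonogashira–lactonization of a (7S)-propargylic alcohol (C1–C9) with (Z)-3-chloro-3-iodoacrylic acid (C10–C12). The carbinol comes from asymmetric alkynylation of a Z-enal; C7 relays its chirality to C12 and is then erased.
5. Ring order: butenolide (temporary O-heterocycle) first, cyclopentenone last.

Assumption: (R,R)-ProPhenol is taken as the ligand antipode that gives the 7S carbinol in step 3 (checked by Mosher analysis; otherwise the (S,S) ligand is used unchanged); prostane numbering C1–C20 is used for chain atoms throughout.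

Step 1
Reactants: 1 methyl hex-5-enoate; 2 (2Z)-but-2-ene-1,4-diol
Product: 3 methyl (5Z)-7-hydroxyhept-5-enoate
Conditions: 2 (3 equiv), Ru(=CHC6H4-2-Oi-Pr)(1,3-dimesitylimidazolidin-2-ylidene)(3,6-dichlorobenzene-1,2-dithiolate) (4 mol%), THF, 22 °C, 8 h
Reagents that add atoms: none
Why: Z-selective olefin cross-metathesis, in which the dithiolate ligand forces both ruthenacyclobutane substituents to one side so the Z-allylic alcohol forms kinetically from the Z-diol partner; no stereocentre is made.

Step 2
Reactants: 3 methyl (5Z)-7-hydroxyhept-5-enoate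
Product: 4 methyl (5Z)-7-oxohept-5-enoate
Conditions: Dess–Martin periodinane (1.2 equiv), pyridine (3 equiv), CH2Cl2, 0 °C, 1 h; used crude at once
Reagents that add atoms: none
Why: Dess–Martin oxidation of a primary allylic alcohol under buffered, cold, non-enolizing conditions gives the Z-enal without Z-to-E isomerization; no stereocentre is made.

Step 3
Reactants: 4 methyl (5Z)-7-oxohept-5-enoate; 5 ethynyltrimethylsilane
Product: 7 methyl (5Z,7S)-7-hydroxy-9-(trimethylsilyl)non-5-en-8-ynoate, via alkynylzinc 6 (not isolated)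
Conditions: 5 (3 equiv), Me2Zn (3 equiv), (R,R)-ProPhenol (10 mol%), Ph3P=O (20 mol%), toluene, 4 °C, 48 h; aq NH4Cl
Reagents that add atoms: none
Why: Trost-type dinuclear zinc–ProPhenol asymmetric alkynylation, in which alkynylzinc 6 is delivered inside the chiral Zn2 pocket to one enantioface of the aldehyde by 1,2-addition, which sets C7 as S.

Step 4
Reactants: 7 methyl (5Z,7S)-7-hydroxy-9-(trimethylsilyl)non-5-en-8-ynoate
Product: 8 methyl (5Z,7S)-7-hydroxynon-5-en-8-ynoate
Conditions: K2CO3 (0.2 equiv), MeOH, 0 °C, 1 h
Reagents that add atoms: none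
Why: base-catalysed methanolysis of the alkynyl C–Si bond (protodesilylation) is selective for the alkynylsilane and leaves the methyl ester, the Z-alkene and C7 untouched.

Step 5
Reactants: 9 prop-2-ynoic acid
Product: 10 3-chloroprop-2-ynoic acid
Conditions: NaOH (1.0 equiv), NaOCl (1.1 equiv), H2O, 0 °C, 1 h; HCl to pH 1, Et2O extraction
Reagents that add atoms: sodium hypochlorite, [Na+].[O-]Cl
Why: hypochlorite chlorination of the acetylenic C–H through the alkynide is the classical route to 1-haloalkynes and gives the chloroalkynoic acid.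

Step 6
Reactants: 10 3-chloroprop-2-ynoic acid
Product: 11 (2Z)-3-chloro-3-iodoprop-2-enoic acid
Conditions: NaI (1.05 equiv), AcOH, 20 °C, 3 h, dark
Reagents that add atoms: sodium iodide, [Na+].[I-]
Why: conjugate hydroiodination of an alkynoic acid, in which iodide adds at C3 and protonation at C2 is anti, so iodine ends cis to the carboxyl group as in the propiolic acid to (Z)-3-iodoacrylic acid reaction.

Step 7
Reactants: 8 methyl (5Z,7S)-7-hydroxynon-5-en-8-ynoate; 11 (2Z)-3-chloro-3-iodoprop-2-enoic acid
Product: 13 methyl (5Z,7S,8Z)-8-(3-chloro-5-oxofuran-2(5H)-ylidene)-7-hydroxyoct-5-enoate, via enynoic acid 12 (not isolated)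
Conditions: Pd(PPh3)4 (5 mol%), CuI (10 mol%), Et3N (3 equiv), MeCN, 20 °C, 6 h
Reagents that add atoms: none
Why: Sonogashira coupling takes place only at the C–I bond with retention, and the cis carboxylate of 12 then adds 5-exo-dig anti across the alkyne (tandem coupling–lactonization) to give the (Z)-ylidenebutenolide, which stores O9 as an enol ester and locks C9 cis to C12; C7 is not touched.

Step 8
Reactants: 13 methyl (5Z,7S,8Z)-8-(3-chloro-5-oxofuran-2(5H)-ylidene)-7-hydroxyoct-5-enoate; 14 oct-1-ene
Product: 21 methyl (5Z,7E,12R,14Z)-12-acetoxy-10-chloro-9-oxoprosta-5,7,10,14-tetraen-1-oate, via allylpotassium 15 (not isolated), via allylcerium 16 (not isolated), via lithium alkoxide 17 (not isolated), via open-chain oxidopentadienyl ketone 18 (not isolated), via cyclized dialkoxide 19 (not isolated), via diacetate 20 (not isolated)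
Conditions: 14 (1.3 equiv), n-BuLi (1.2 equiv), KOt-Bu (1.2 equiv), THF, −50 °C, 20 h; CeCl3 (1.6 equiv), −78 °C, 1 h; added slowly to 13 + LiN(SiMe3)2 (1.0 equiv), THF, −78 → −40 °C, 1 h; Ac2O (5 equiv), DMAP (0.2 equiv), −40 → 0 °C; DBU (2 equiv), 0 °C, 30 min
Reagents that add atoms: acetic anhydride, CC(=O)OC(C)=O
Why: Proposed new method: the Z-allylcerium 16 (endo-allylpotassium from Schlosser metalation, transmetalated to trivalent cerium, which attacks carbonyls 1,2 through its unsubstituted terminus with retention of Z) adds to the enol-lactone carbonyl C12 and the C9 enolate is expelled (Fujimoto–Belleau-type opening), which unmasks in an open C20 chain a 9-oxidopentadienyl system whose 10,11-bond is held cis by the former ring and whose cerium-bound C12 ketone closes onto C8 by conrotatory 4π ring closure (as in the allene oxide → oxidopentadienyl cation → cyclopentenone closure and the cis-enedione → 4-hydroxycyclopentenone cyclization); the chelated 7S alkoxide (O7 held in the enolate plane, alkenyl arm perpendicular) sends C12 to the face anti to that arm and the s-cis ketone turns its oxygen inward, which sets C8 as R and C12 in the arrangement that is 12R in 21, and acetylation of both alkoxides followed by DBU-induced E1cB loss of the C7 acetate (loss of the C12 acetate would give a cyclopentadienone) erases C7 and C8 and gives the thermodynamically favored 7E alkene; closest known reactions are the Fujimoto–Belleau reaction, the ylidenebutenolide → cyclopentenedione rearrangement and the aldol–acetylation–elimination endgame of cross-conjugated cyclopentenone prostanoids.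

**Compound list**
1 | methyl hex-5-enoate | C=CCCCC(=O)OC | starting material
2 | (2Z)-but-2-ene-1,4-diol | OC/C=C\CO | starting material
3 | methyl (5Z)-7-hydroxyhept-5-enoate | OC/C=C\CCCC(=O)OC | intermediate
4 | methyl (5Z)-7-oxohept-5-enoate | O=C/C=C\CCCC(=O)OC | intermediate
5 | ethynyltrimethylsilane | C#C[Si](C)(C)C | starting material
6 | methyl[(trimethylsilyl)ethynyl]zinc | C[Zn]C#C[Si](C)(C)C | intermediate
7 | methyl (5Z,7S)-7-hydroxy-9-(trimethylsilyl)non-5-en-8-ynoate | C[Si](C)(C)C#C[C@@H](O)/C=C\CCCC(=O)OC | intermediate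
8 | methyl (5Z,7S)-7-hydroxynon-5-en-8-ynoate | C#C[C@@H](O)/C=C\CCCC(=O)OC | intermediate
9 | prop-2-ynoic acid (propiolic acid) | C#CC(=O)O | starting material
10 | 3-chloroprop-2-ynoic acid | ClC#CC(=O)O | intermediate
11 | (2Z)-3-chloro-3-iodoprop-2-enoic acid (iodine cis to CO2H) | OC(=O)/C=C(\I)Cl | intermediate
12 | (2E,6S,7Z)-3-chloro-6-hydroxy-12-methoxy-12-oxododeca-2,7-dien-4-ynoic acid (alkyne cis to CO2H) | COC(=O)CCC/C=C\[C@H](O)C#C/C(Cl)=C\C(=O)O | intermediate
13 | methyl (5Z,7S,8Z)-8-(3-chloro-5-oxofuran-2(5H)-ylidene)-7-hydroxyoct-5-enoate (C1–C12; ring O is O9, lactone C=O is C12) | COC(=O)CCC/C=C\[C@H](O)/C=C1\OC(=O)C=C1Cl | intermediate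
14 | oct-1-ene | C=CCCCCCC | starting material
15 | (2Z)-oct-2-en-1-ylpotassium | CCCCC/C=C\C[K] | intermediate
16 | dichloro[(2Z)-oct-2-en-1-yl]cerium | CCCCC/C=C\C[Ce](Cl)Cl | intermediate
17 | lithium alkoxide of 13 | [Li+].COC(=O)CCC/C=C\[C@H]([O-])/C=C1\OC(=O)C=C1Cl | intermediate
18 | lithium dichlorocerium salt of methyl (5Z,7S,8Z,10E,14Z)-10-chloro-7,9-dioxido-12-oxoicosa-5,8,10,14-tetraenoate | COC(=O)CCC/C=C\[C@H]([O-])/C=C(\[O-])/C(Cl)=C\C(=O)C/C=C\CCCCC.[Li+].[Ce+3].[Cl-].[Cl-] | intermediate
19 | lithium dichlorocerium salt of methyl (5Z,7S,8R,12S,14Z)-10-chloro-7,12-dioxido-9-oxoprosta-5,10,14-trien-1-oate (12S here is the same spatial arrangement as 12R in 21; the CIP ranks of C8 and C11 swap once C8 is sp2) | COC(=O)CCC/C=C\[C@H]([O-])[C@H]1C(=O)C(Cl)=C[C@]1([O-])C/C=C\CCCCC.[Li+].[Ce+3].[Cl-].[Cl-] | intermediate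
20 | methyl (5Z,7S,8R,12S,14Z)-7,12-diacetoxy-10-chloro-9-oxoprosta-5,10,14-trien-1-oate | COC(=O)CCC/C=C\[C@H](OC(C)=O)[C@H]1C(=O)C(Cl)=C[C@]1(OC(C)=O)C/C=C\CCCCC | intermediate
21 | methyl (5Z,7E,12R,14Z)-12-acetoxy-10-chloro-9-oxoprosta-5,7,10,14-tetraen-1-oate | CCCCC/C=C\C[C@@]1(OC(C)=O)C=C(Cl)C(=O)/C1=C/C=C\CCCC(=O)OC | target

**Totals**
Total step count: 8. Longest linear sequence: 6 (steps 1, 2, 3, 4, 7, 8).

**Steps most likely to fail**

Step 8. The risks are attack of 16 through its substituted terminus or loss of its Z geometry, competing attack at the C1 methyl ester or a second addition to the C12 ketone, and an imperfect relay from C7 to C12. The sense of that relay rests on the chelate model and on the inward turn of the ketone oxygen; if it runs the other way, the (S,S) ligand in step 3 corrects it. The fallback sets out from 13 and comes back at 21, and brings the ω-chain in as its alkyne. Compound 13 is deprotonated with LiN(SiMe3)2 and treated at −20 °C in THF with octa-1,2-dien-3-ylzinc bromide F1 (made from 1-bromooct-2-yne and zinc dust). This reagent transfers the oct-2-ynyl group by SE2′ attack at C12, has no alkene geometry to lose and spares alkyl esters. Ring opening and C8–C12 closure follow as before, and aqueous NH4Cl gives the isolable diol methyl (5Z,7S,8R,12S)-10-chloro-7,12-dihydroxy-9-oxoprosta-5,10-dien-14-yn-1-oate F2, from which any C12 epimer is removed by chromatography. Ac2O, DMAP and Et3N, then DBU, give through the diacetate methyl (5Z,7S,8R,12S)-7,12-diacetoxy-10-chloro-9-oxoprosta-5,10-dien-14-yn-1-oate F3 the 14,15-didehydro compound methyl (5Z,7E,12R)-12-acetoxy-10-chloro-9-oxoprosta-5,7,10-trien-14-yn-1-oate F4. Semihydrogenation over Pd/CaCO3 poisoned with Pb(OAc)2 and quinoline (H2, 1 atm, EtOAc, 0 °C) reduces the isolated alkyne to the 14Z alkene and returns to 21.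

Step 7. The risks are 6-endo closure to the pyranone, a second coupling at the C–Cl bond, and loss of iodide geometry in 11 before coupling. The fallback sets out from 8 and 11 and comes back at 13, and separates coupling from ring closure. Copper-free coupling (PdCl2(PPh3)2 3 mol%, Et3N, THF, 0 °C) stops at the open-chain acid 12, which is isolated. Catalytic AgNO3 (acetone, 20 °C) then closes it by 5-exo-dig anti oxy-argentation and protodemetalation, which favors the Z-ylidene five-membered lactone, to give 13. No new compound is made.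

Step 3. The risks are modest enantioselectivity with a Z-enal and Z-to-E isomerization of 4 on zinc. The fallback sets out from 4 and comes back at 7, and moves the asymmetric event from C–C bond formation to a ketone reduction. Commercial lithium (trimethylsilyl)acetylide (THF, −78 °C) adds to 4 to give the racemic alcohol methyl (5Z)-7-hydroxy-9-(trimethylsilyl)non-5-en-8-ynoate F5. MnO2 (CH2Cl2, 0 °C) gives the ynone methyl (5Z)-7-oxo-9-(trimethylsilyl)non-5-en-8-ynoate F6. Base-free asymmetric transfer hydrogenation with RuCl[(S,S)-TsDPEN](p-cymene) in i-PrOH, which reduces alkynyl ketones with high enantioselectivity, gives 7.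

Further compounds
F1 | step 8 | octa-1,2-dien-3-ylzinc bromide | CCCCCC(=C=C)[Zn]Br
F2 | step 8 | methyl (5Z,7S,8R,12S)-10-chloro-7,12-dihydroxy-9-oxoprosta-5,10-dien-14-yn-1-oate | COC(=O)CCC/C=C\[C@H](O)[C@H]1C(=O)C(Cl)=C[C@]1(O)CC#CCCCCC
F3 | step 8 | methyl (5Z,7S,8R,12S)-7,12-diacetoxy-10-chloro-9-oxoprosta-5,10-dien-14-yn-1-oate | COC(=O)CCC/C=C\[C@H](OC(C)=O)[C@H]1C(=O)C(Cl)=C[C@]1(OC(C)=O)CC#CCCCCC
F4 | step 8 | methyl (5Z,7E,12R)-12-acetoxy-10-chloro-9-oxoprosta-5,7,10-trien-14-yn-1-oate | CCCCCC#CC[C@@]1(OC(C)=O)C=C(Cl)C(=O)/C1=C/C=C\CCCC(=O)OC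
F0 | step 7 | none | none
F5 | step 3 | methyl (5Z)-7-hydroxy-9-(trimethylsilyl)non-5-en-8-ynoate (racemic) | C[Si](C)(C)C#CC(O)/C=C\CCCC(=O)OC
F6 | step 3 | methyl (5Z)-7-oxo-9-(trimethylsilyl)non-5-en-8-ynoate | C[Si](C)(C)C#CC(=O)/C=C\CCCC(=O)OC
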